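## Structural features

The target is a 2,3-dihydrobenzofuran: benzene ring A fused to a five-membered oxygen ring made of O1, C2, C3, C3a and C7a. C2 carries a 4-hydroxyphenyl group, C3 a carboxamide and C5 of ring A an (E)-acrylamide; both amide nitrogens bear a 4-guanidinobutyl chain. The only stereocentres, C2 and C3, are adjacent, both R, and hold the aryl and carboxamide groups trans. C3–H is benzylic and alpha to a carbonyl, so C3 can be epimerised, with trans as the stable arrangement. C2–O1 is a benzylic aryl ether para to a phenol oxygen, so it is sensitive to strong acid and to hydrogenolysis; the acrylamide rules out hydrogenation, and the two guanidines have to stay masked until the end. A carbonyl at C3 makes O1 a beta leaving group and C2–C3 a retro-aldol bond, so the real difficulty is to fix the absolute configuration at C2 and the trans relationship without passing through an intermediate that can open the ring. The key step uses the fact that O1 sits on C7a, para to the carbon substituent at C5: with that carbon as a nitrile, a fluorine on C7a can be displaced by the oxygen on C2.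

## Logic of the disconnections

19 to 18: the four N–CO2t-Bu bonds and the aryl O–t-Bu bond are cut. All five masks fall to one acid, so the polar, basic target appears only in the last operation and 18 can still be purified on silica. The forward step must keep acid exposure short enough to spare C2–O1 and must trap tert-butyl cations.

18 to 16 and two molecules of 17: both amide C–N bonds are cut. The two amine partners are identical, so one coupling serves both carboxyl groups and the route becomes convergent. The forward step must activate the C3 acid without opening the ring; epimerisation there can only return the stable trans isomer.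

16 to 14 (through 15): the C3 carboxyl is traced back to a hydroxymethyl group. The C5 side chain needs a hydride step, and that step is placed before any carboxylic acid exists. Oxidising first and reducing the nitrile afterwards would force a hydride reagent to distinguish a nitrile from an aluminium carboxylate. The reordering costs no step; it demands an alcohol-to-acid oxidation that leaves an acrylic acid and two aryl ethers alone.

14 to 12 (through 13): the acrylic Cα=Cβ bond is cut in the sense of a Knoevenagel–Doebner condensation. The side chain shrinks to a formyl group. The forward step needs a single aldehyde in the molecule, which holds because C3 is at the alcohol level.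

12 to 10 (through 11): the C5 formyl goes back to the nitrile and the C3 hydroxymethyl to a formyl group, so one hydride reagent serves both. This restores the nitrile that activates the key step. The reduction must stop at the aldimine stage.

10 to 7 (through 8 and 9): the C3 formyl is traced to a vinyl group by ozonolysis, and C3 is inverted at the aldehyde, the one stage where it equilibrates under mild base. The gain is that 7 has no carbonyl beta to O1. The cleavage must prefer the terminal alkene over an electron-rich arene, and the equilibration must not open the ring.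

7 to 6: O1–C7a is cut. The para nitrile makes fluoride displacement feasible, and the C2 stereocentre arrives intact from an open chain because its C–O bond is never broken. The bicycle reduces to an acyclic diaryl butenol. The forward step needs O-arylation to outrun deprotonation at C3–H; the cis outcome is accepted because C3 is corrected afterwards.

6 to 3 and 4 (through 5): the bond between the carbinol carbon and the benzylic carbon is cut in the sense of an allylboration, which sets both stereocentres at once. The E geometry of 3 fixes the anti relationship and a chiral acid fixes the absolute sense. Anti is used, not syn, because the E boronate is the isomer the borylation delivers. The demand is a geometrically pure E boronate and good facial control.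

3 to 2 to 1: the C–B bond is cut with allylic transposition, then the C–C bond to the vinyl group. This reaches a bought aldehyde in two operations. The demands are linear E selectivity in the borylation and attack at the aldehyde, not the nitrile, in the Grignard addition.

## Other disconnections considered

Alternative 1: The cut removes three ring-A bonds (C3a–C7a, C4–C5, C6–C7), so ring A and the oxygen ring form together. In the forward key step the 1,6-diyne A2, whose O1 is an ethynyl ether oxygen and whose C3 carries an ethynyl group, would be cyclotrimerised with ethyne A3 on RhCl(PPh3)3 to give A1.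
- In its favour: both stereocentres are set on an open chain in the final trans relationship, so no C3 inversion is needed; three C–C bonds and two rings form in one operation. On bond economy and on avoiding an epimerisation stage it is better than the chosen plan, and it is its equal in keeping the C2–O bond unbroken.
- Against it here: A2 contains an alkynyl ether of a secondary benzylic alcohol. Making it needs strong base and extra steps, and such ethers with a beta hydrogen can fragment thermally. A1 has hydrogen at C5, so the C5 carbon would have to be added afterwards by electrophilic substitution in competition with the electron-rich tert-butoxyphenyl ring, followed by a Heck reaction, silyl removal and oxidation at C3. A substituted alkyne in place of A3 would raise a C5 versus C6 regiochemistry problem.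
- Comparison: both closures are known reaction types, though the SNAr follows a single pathway and metal-mediated alkyne assembly with an oxygen-substituted alkyne is less predictable. The chosen plan carries the C5 carbon from the first step and uses it as the activator, and it is estimated to be several steps shorter.

Alternative 2: The cut is C3–C3a, read as a reverse 1,2-aryl shift back to flavanone A5. In the forward key step PhI(OAc)2 and H2SO4 in HC(OMe)3 would attack the enol ether of A5 at C3 with trivalent iodine; C4a then migrates from the carbonyl carbon to C3, contracting the pyranone to the methyl ester A4.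
- In its favour: A5 is a few steps from simple aromatic precursors. A4 comes out trans with C3 already at the acid level, and its C5 bromide would let a Heck reaction attach the acrylamide arm without any redox at C5. On step count and on needing no C3 inversion or oxidation-level change it is better than the chosen plan.
- Against it here: A5 must be enantioenriched, and its C2 centre can be lost through reversible ring opening under the strongly acidic conditions. The oxidative rearrangement competes with aryl migration from C2 and with dehydrogenation; the balance depends on the electron density of the C2 aryl, which is why a sulfonate and not an ether masks the phenol, and the sulfonate needs a later basic cleavage.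
- Comparison: the chosen plan fixes C2 by an established catalytic allylboration and never breaks the C2–O bond, so it is better on stereochemical security and on mechanistic cleanliness. The alternative is the better on length.

Alternative 3: The cut is O1–C2. In the forward key step a chiral BINOL-derived phosphoric acid would dehydrate the 4-hydroxybenzylic alcohol A7 (all four stereoisomers) to the para-quinone methide A8, and the ortho phenol would add to its exocyclic carbon in a 5-exo-trig closure to give A6.
- In its favour: A7 comes from one aldol union and its stereochemistry is irrelevant because the carbinol is erased in A8. The phenol needs no protecting group, C3 is an ester from the start, and the bromide again allows a Heck reaction. On step count and protecting-group economy it is better than the chosen plan, and it is its equal in ring-closure mode.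
- Against it here: all stereocontrol rests on a chiral anion steering an intramolecular 1,6-addition that must also set C3. That requires C3 of A8 to equilibrate faster than the ring closes; otherwise the isomers do not converge. A6 carries a free para-hydroxyphenyl at C2 and could re-ionise to A8 under the same acid, and any achiral acid could catalyse a racemic background closure.
- Comparison: both plans close the oxygen ring by a C–O bond. There C2 is created in the key step under catalyst control whose outcome is hard to predict; here C2 is created earlier by a known reaction and the key step cannot disturb it. The chosen plan is better on predictability, the alternative on length.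

Key step: step 4

Assumption: the (R) phosphoric acid is taken to direct Re-face attack on 4 as it does on other aryl aldehydes (the (S) acid would be used otherwise), and 19 is listed as the neutral bis-guanidine although acidolysis delivers its bis(trifluoroacetate) salt.

## Route

Step 1
Reactants: 1 4-fluoro-3-formylbenzonitrile
Product: 2 (±)-4-fluoro-3-(1-hydroxyprop-2-en-1-yl)benzonitrile
Conditions: CH2=CHMgBr (1.05 equiv), THF, −78 °C; aq. NH4Cl
Reagents that add atoms: vinylmagnesium bromide (CH2=CHMgBr), C=C[Mg]Br
Why: Grignard 1,2-addition; at −78 °C the aldehyde is far more electrophilic than the nitrile or the fluorinated ring carbon, and the carbinol centre is deliberately racemic because step 2 turns it into a trigonal carbon.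

Step 2
Reactants: 2 (±)-4-fluoro-3-(1-hydroxyprop-2-en-1-yl)benzonitrile
Product: 3 4-fluoro-3-[(1E)-3-(4,4,5,5-tetramethyl-1,3,2-dioxaborolan-2-yl)prop-1-en-1-yl]benzonitrile
Conditions: Pd(MeCN)4(BF4)2 (5 mol%), B2pin2 (1.2 equiv), DMSO/MeOH (1:1), 40 °C
Reagents that add atoms: bis(pinacolato)diboron, CC1(C)OB(OC1(C)C)B1OC(C)(C)C(C)(C)O1
Why: Palladium-catalysed direct borylation of an allylic alcohol: the diboron activates the hydroxyl, ionisation gives an η3-allyl complex of divalent palladium, and boron goes to the unsubstituted terminus, so the branched alcohol should transpose to the linear boronate with the conjugated E double bond; nitrile and aryl fluoride are spectators.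

Step 3
Reactants: 3 4-fluoro-3-[(1E)-3-(4,4,5,5-tetramethyl-1,3,2-dioxaborolan-2-yl)prop-1-en-1-yl]benzonitrile (1.2 equiv); 4 4-tert-butoxybenzaldehyde
Product: 6 3-[(1R,2S)-1-(4-tert-butoxyphenyl)-1-hydroxybut-3-en-2-yl]-4-fluorobenzonitrile (anti), via borate ester 5 (not isolated)
Conditions: (R)-3,3'-bis(2,4,6-triisopropylphenyl)-1,1'-binaphthyl-2,2'-diyl hydrogen phosphate [(R)-TRIP] (5 mol%), 4 Å MS, toluene, −30 °C; aq. NaHCO3
Reagents that add atoms: none
Why: Chiral phosphoric acid-catalysed allylboration through a closed six-membered chair transition state: the E γ-aryl group sits equatorial and becomes the anti relationship, while the acid, hydrogen-bonded to a boronate oxygen and the formyl hydrogen, should expose the Re face of 4, giving 1R and therefore 2S; the B–O bond of 5 is cleaved in the work-up.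

Step 4
Reactants: 6 3-[(1R,2S)-1-(4-tert-butoxyphenyl)-1-hydroxybut-3-en-2-yl]-4-fluorobenzonitrile
Product: 7 (2R,3S)-2-(4-tert-butoxyphenyl)-3-ethenyl-2,3-dihydro-1-benzofuran-5-carbonitrile (cis)
Conditions: Cs2CO3 (2 equiv), DMF, 60 °C
Reagents that add atoms: none
Why: Carbonate generates a low stationary concentration of the secondary alkoxide, which adds to the fluorine-bearing carbon C7a to give a Meisenheimer anion delocalised over ring A onto the para nitrile at C5; loss of fluoride restores the arene with O1–C7a in place. The closest known reaction type is the intramolecular SNAr etherification of a fluoroarene activated by a para acceptor. The one ring formed, the dihydrofuran, closes in a 5-exo-trig mode, since the π bond that takes up the electrons lies outside the new ring. No stereocentre is created: the carbinol C–O bond is never broken, so 1R of 6 becomes 2R of 7, C3 is untouched, and the anti open-chain relationship maps onto the cis ring. The selectivity needed is chemoselectivity for O-arylation over deprotonation of the benzylic, allylic C3–H (which would move the vinyl double bond into conjugation), over fragmentation of the homoallylic alkoxide and over intermolecular substitution. It is secured by the para nitrile, which makes displacement fast with a base too weak to ionise C3–H, by the five-membered tether, and by the vinyl group, which unlike a carbonyl gives the alkoxide no retro-aldol exit. The cis outcome is accepted because C3 is corrected in step 5.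

Step 5
Reactants: 7 (2R,3S)-2-(4-tert-butoxyphenyl)-3-ethenyl-2,3-dihydro-1-benzofuran-5-carbonitrile
Product: 10 (2R,3R)-2-(4-tert-butoxyphenyl)-3-formyl-2,3-dihydro-1-benzofuran-5-carbonitrile (trans), via ozonide 8 (not isolated), via cis aldehyde 9 (not isolated)
Conditions: O3, CH2Cl2, −78 °C (Sudan Red 7B end point); N2 purge; Et3N (2 equiv), −78 → 0 °C; DBU (1.5 equiv), 0 °C → rt
Reagents that add atoms: ozone, [O-][O+]=O
Why: Criegee ozonolysis in a non-participating solvent gives the terminal 1,2,4-trioxolane 8; amine base removes a proton from its unsubstituted CH2 and E1cB fragmentation releases aldehyde 9 and formate without a reductant and without free formaldehyde. DBU then equilibrates C3 through the enolate to the more stable trans isomer 10; C2 should be safe because expulsion of O1 from that enolate is the reverse of a disfavoured 5-endo-trig closure.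

Step 6
Reactants: 10 (2R,3R)-2-(4-tert-butoxyphenyl)-3-formyl-2,3-dihydro-1-benzofuran-5-carbonitrile
Product: 12 (2R,3S)-2-(4-tert-butoxyphenyl)-3-(hydroxymethyl)-2,3-dihydro-1-benzofuran-5-carbaldehyde (trans), via aldimine 11 (not isolated)
Conditions: i-Bu2AlH (3.2 equiv), CH2Cl2, −78 → 0 °C; aq. KNaC4H4O6 (potassium sodium tartrate), then aq. citric acid, rt
Reagents that add atoms: water, O
Why: i-Bu2AlH reduction: the C3 aldehyde goes at once to the aluminium alkoxide and the nitrile accepts one hydride to give an N-aluminio aldimine that resists further reduction at low temperature; mild aqueous acid hydrolyses 11 to the aldehyde. Placing the hydride step before any carboxylic acid exists removes the nitrile-versus-carboxylate question, and C3 cannot epimerise once it bears a hydroxymethyl group.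

Step 7
Reactants: 12 (2R,3S)-2-(4-tert-butoxyphenyl)-3-(hydroxymethyl)-2,3-dihydro-1-benzofuran-5-carbaldehyde
Product: 14 (2E)-3-[(2R,3S)-2-(4-tert-butoxyphenyl)-3-(hydroxymethyl)-2,3-dihydro-1-benzofuran-5-yl]prop-2-enoic acid, via arylidenemalonic acid 13 (not isolated)
Conditions: CH2(CO2H)2 (3 equiv), pyridine, piperidine (0.1 equiv), 90 °C
Reagents that add atoms: malonic acid, OC(=O)CC(O)=O
Why: Knoevenagel condensation in the Doebner modification: the piperidine-derived iminium of the aromatic aldehyde is attacked by malonate, and 13 loses CO2 in hot pyridine to give the E acrylic acid; the primary alcohol and the aryl tert-butyl ether are inert to the buffered amine medium.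

Step 8
Reactants: 14 (2E)-3-[(2R,3S)-2-(4-tert-butoxyphenyl)-3-(hydroxymethyl)-2,3-dihydro-1-benzofuran-5-yl]prop-2-enoic acid
Product: 16 (2R,3R)-2-(4-tert-butoxyphenyl)-5-[(1E)-2-carboxyethenyl]-2,3-dihydro-1-benzofuran-3-carboxylic acid, via formyl acid 15 (not isolated)
Conditions: TEMPO (0.2 equiv), PhI(OAc)2 (2.5 equiv), MeCN/H2O (1:1), rt
Reagents that add atoms: water, O
Why: Oxoammonium (TEMPO) catalysis with PhI(OAc)2 as terminal oxidant takes the primary alcohol to aldehyde 15 and, through its hydrate in the aqueous medium, on to the carboxylic acid; the electron-poor acrylic double bond and the aryl ethers should not react, and 15 already has the stable trans arrangement.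

Step 9
Reactants: 16 (2R,3R)-2-(4-tert-butoxyphenyl)-5-[(1E)-2-carboxyethenyl]-2,3-dihydro-1-benzofuran-3-carboxylic acid; 17 N,N'-di-Boc-agmatine, N-(4-aminobutyl)-N',N''-bis(tert-butoxycarbonyl)guanidine (2.2 equiv)
Product: 18 (2R,3R)-N-{4-[N',N''-bis(tert-butoxycarbonyl)guanidino]butyl}-5-[(1E)-3-({4-[N',N''-bis(tert-butoxycarbonyl)guanidino]butyl}amino)-3-oxoprop-1-en-1-yl]-2-(4-tert-butoxyphenyl)-2,3-dihydro-1-benzofuran-3-carboxamide
Conditions: N,N'-diisopropylcarbodiimide (2.4 equiv), HOBt (2.4 equiv), DMF/CH2Cl2, 0 °C → rt
Reagents that add atoms: none
Why: Carbodiimide/HOBt amide coupling at both carboxyl groups with the only nucleophilic nitrogen of 17, its primary amine (the doubly carbamoylated guanidine is neither basic nor nucleophilic); any epimerisation at C3 through the active ester can only lead back to the stable trans isomer.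

Step 10
Reactants: 18 (2R,3R)-N-{4-[N',N''-bis(tert-butoxycarbonyl)guanidino]butyl}-5-[(1E)-3-({4-[N',N''-bis(tert-butoxycarbonyl)guanidino]butyl}amino)-3-oxoprop-1-en-1-yl]-2-(4-tert-butoxyphenyl)-2,3-dihydro-1-benzofuran-3-carboxamide
Product: 19 (2R,3R)-N-(4-guanidinobutyl)-5-{(1E)-3-[(4-guanidinobutyl)amino]-3-oxoprop-1-en-1-yl}-2-(4-hydroxyphenyl)-2,3-dihydro-1-benzofuran-3-carboxamide (CNP0497893.1)
Conditions: CF3CO2H/CH2Cl2 (1:1), anisole (10 equiv), H2O (2 vol%), 0 °C → rt
Reagents that add atoms: none
Why: Acidolysis by an E1 path removes the four tert-butyl carbamates (with loss of CO2) and the aryl tert-butyl ether in one operation; anisole and water intercept the tert-butyl cations before they alkylate the freed phenol ring, and no hydride-donating silane is used, so the benzylic C2–O1 bond is not exposed to ionic hydrogenation.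

## Compound list

1 | 4-fluoro-3-formylbenzonitrile | N#Cc1ccc(F)c(C=O)c1 | starting material
2 | (±)-4-fluoro-3-(1-hydroxyprop-2-en-1-yl)benzonitrile | N#Cc1ccc(F)c(c1)C(O)C=C | intermediate
3 | 4-fluoro-3-[(1E)-3-(4,4,5,5-tetramethyl-1,3,2-dioxaborolan-2-yl)prop-1-en-1-yl]benzonitrile | N#Cc1ccc(F)c(c1)/C=C/CB1OC(C)(C)C(C)(C)O1 | intermediate
4 | 4-tert-butoxybenzaldehyde | CC(C)(C)Oc1ccc(C=O)cc1 | starting material
5 | 3-{(1R,2S)-1-(4-tert-butoxyphenyl)-1-[(4,4,5,5-tetramethyl-1,3,2-dioxaborolan-2-yl)oxy]but-3-en-2-yl}-4-fluorobenzonitrile | N#Cc1ccc(F)c(c1)[C@H](C=C)[C@@H](OB1OC(C)(C)C(C)(C)O1)c1ccc(OC(C)(C)C)cc1 | intermediate (not isolated)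
6 | 3-[(1R,2S)-1-(4-tert-butoxyphenyl)-1-hydroxybut-3-en-2-yl]-4-fluorobenzonitrile (anti) | N#Cc1ccc(F)c(c1)[C@H](C=C)[C@@H](O)c1ccc(OC(C)(C)C)cc1 | intermediate
7 | (2R,3S)-2-(4-tert-butoxyphenyl)-3-ethenyl-2,3-dihydro-1-benzofuran-5-carbonitrile (cis) | N#Cc1ccc2c(c1)[C@H](C=C)[C@H](c1ccc(OC(C)(C)C)cc1)O2 | intermediate
8 | (2R,3S)-2-(4-tert-butoxyphenyl)-3-(1,2,4-trioxolan-3-yl)-2,3-dihydro-1-benzofuran-5-carbonitrile (cis; trioxolane carbon as a mixture) | N#Cc1ccc2c(c1)[C@H](C3OCOO3)[C@H](c1ccc(OC(C)(C)C)cc1)O2 | intermediate (not isolated)
9 | (2R,3S)-2-(4-tert-butoxyphenyl)-3-formyl-2,3-dihydro-1-benzofuran-5-carbonitrile (cis) | N#Cc1ccc2c(c1)[C@H](C=O)[C@H](c1ccc(OC(C)(C)C)cc1)O2 | intermediate (not isolated)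
10 | (2R,3R)-2-(4-tert-butoxyphenyl)-3-formyl-2,3-dihydro-1-benzofuran-5-carbonitrile (trans) | N#Cc1ccc2c(c1)[C@@H](C=O)[C@H](c1ccc(OC(C)(C)C)cc1)O2 | intermediate
11 | [(2R,3S)-2-(4-tert-butoxyphenyl)-5-(iminomethyl)-2,3-dihydro-1-benzofuran-3-yl]methanol (trans; present as its aluminium derivative before the quench) | N=Cc1ccc2c(c1)[C@@H](CO)[C@H](c1ccc(OC(C)(C)C)cc1)O2 | intermediate (not isolated)
12 | (2R,3S)-2-(4-tert-butoxyphenyl)-3-(hydroxymethyl)-2,3-dihydro-1-benzofuran-5-carbaldehyde (trans) | O=Cc1ccc2c(c1)[C@@H](CO)[C@H](c1ccc(OC(C)(C)C)cc1)O2 | intermediate
13 | 2-{[(2R,3S)-2-(4-tert-butoxyphenyl)-3-(hydroxymethyl)-2,3-dihydro-1-benzofuran-5-yl]methylidene}propanedioic acid | OC(=O)C(C(O)=O)=Cc1ccc2c(c1)[C@@H](CO)[C@H](c1ccc(OC(C)(C)C)cc1)O2 | intermediate (not isolated)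
14 | (2E)-3-[(2R,3S)-2-(4-tert-butoxyphenyl)-3-(hydroxymethyl)-2,3-dihydro-1-benzofuran-5-yl]prop-2-enoic acid | OC(=O)/C=C/c1ccc2c(c1)[C@@H](CO)[C@H](c1ccc(OC(C)(C)C)cc1)O2 | intermediate
15 | (2E)-3-[(2R,3R)-2-(4-tert-butoxyphenyl)-3-formyl-2,3-dihydro-1-benzofuran-5-yl]prop-2-enoic acid | OC(=O)/C=C/c1ccc2c(c1)[C@@H](C=O)[C@H](c1ccc(OC(C)(C)C)cc1)O2 | intermediate (not isolated)
16 | (2R,3R)-2-(4-tert-butoxyphenyl)-5-[(1E)-2-carboxyethenyl]-2,3-dihydro-1-benzofuran-3-carboxylic acid | OC(=O)/C=C/c1ccc2c(c1)[C@@H](C(O)=O)[C@H](c1ccc(OC(C)(C)C)cc1)O2 | intermediate
17 | N,N'-di-Boc-agmatine, N-(4-aminobutyl)-N',N''-bis(tert-butoxycarbonyl)guanidine | NCCCCN=C(NC(=O)OC(C)(C)C)NC(=O)OC(C)(C)C | starting material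
18 | (2R,3R)-N-{4-[N',N''-bis(tert-butoxycarbonyl)guanidino]butyl}-5-[(1E)-3-({4-[N',N''-bis(tert-butoxycarbonyl)guanidino]butyl}amino)-3-oxoprop-1-en-1-yl]-2-(4-tert-butoxyphenyl)-2,3-dihydro-1-benzofuran-3-carboxamide | CC(C)(C)OC(=O)NC(NC(=O)OC(C)(C)C)=NCCCCNC(=O)/C=C/c1ccc2c(c1)[C@@H](C(=O)NCCCCN=C(NC(=O)OC(C)(C)C)NC(=O)OC(C)(C)C)[C@H](c1ccc(OC(C)(C)C)cc1)O2 | intermediate
19 | (2R,3R)-N-(4-guanidinobutyl)-5-{(1E)-3-[(4-guanidinobutyl)amino]-3-oxoprop-1-en-1-yl}-2-(4-hydroxyphenyl)-2,3-dihydro-1-benzofuran-3-carboxamide | NC(N)=NCCCCNC(=O)/C=C/c1ccc2c(c1)[C@@H](C(=O)NCCCCN=C(N)N)[C@H](c1ccc(O)cc1)O2 | target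

## Step count and least certain steps

Total: 10 steps. Longest linear sequence: 10 steps (1 to 19); 4 and 17 enter as bought building blocks.

Step 4 (key step). The closure may be slow at the low alkoxide concentration a carbonate provides, and forcing it could let base remove the benzylic, allylic C3–H and move the vinyl double bond into conjugation. Fallback from 6: silylation (Me3SiCl, imidazole, CH2Cl2, 0 °C) gives the trimethylsilyl ether F1. Catalytic CsF in DMF at rt to 40 °C then unmasks one alkoxide, which closes the ring; the fluoride it expels desilylates the next molecule, so no stoichiometric base is ever present. This known fluoride-catalysed coupling of silyl ethers with activated fluoroarenes returns to the route at 7.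

Step 3. The electron-poor γ-aryl allylboronate may add slowly, so the uncatalysed pathway could compete and lower facial selectivity, and a 1,3-boron shift could scramble the E geometry and with it the anti selectivity. Fallback from 3 and 4: the uncatalysed allylboration (toluene, rt, same hydrolytic work-up) goes through the same chair transition state and should give the racemic anti alcohol F2. Its enantiomers are separated by preparative chromatography on a chiral carbamate stationary phase, and the (1R,2S) enantiomer is 6, where the route is rejoined.

Step 5. Ozone may attack the electron-rich tert-butoxyphenyl ring, the amine may abstract the ozonide proton on the substituted carbon (over-oxidation to the acid), and the enolate may expel the cyanophenoxide O1, which would open the ring and erase C2. Fallback from 7: dihydroxylation (OsO4 cat., N-methylmorpholine N-oxide, acetone/water) gives the diol F3 as carbinol epimers. NaIO4 in THF/water cleaves it to 9, with formaldehyde removed in the aqueous work-up. 9 is then equilibrated with pyrrolidine and AcOH (catalytic, CH2Cl2) through its enamine, a neutral and less electron-rich intermediate than the enolate, returning at 10.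

Step 2. Solvolysis of the allyl intermediate by methanol, protodeboronation, incomplete E selectivity or nitrile coordination to the cationic palladium could lower efficiency. Fallback from 2: ClCO2Me and pyridine give the branched methyl carbonate F4. Copper-catalysed γ-selective borylation (CuCl, Xantphos, KOt-Bu, B2pin2, THF, rt) then adds boryl-copper across the terminal double bond and eliminates the carbonate, giving the linear E boronate and returning at 3.

Step 10. The long acid exposure that doubly carbamoylated guanidines need may allow tert-butylation of the freed phenol ring or ionisation of the benzylic C2–O1 bond with loss of C2 integrity. Fallback from 16: N,N'-diisopropylcarbodiimide and N-hydroxysuccinimide give the bis(N-succinimidyl) ester F5. It acylates unprotected agmatine (as its sulfate, NaHCO3, DMF/H2O) at the primary amine only, because the guanidinium stays protonated, giving the O-tert-butyl-protected bis-guanidine F6. A brief treatment with dilute CF3CO2H in CH2Cl2 with anisole then removes the single tert-butyl ether and returns at 19.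

## Further compounds

F1 | step 4 | 3-[(1R,2S)-1-(4-tert-butoxyphenyl)-1-(trimethylsilyloxy)but-3-en-2-yl]-4-fluorobenzonitrile | N#Cc1ccc(F)c(c1)[C@H](C=C)[C@@H](O[Si](C)(C)C)c1ccc(OC(C)(C)C)cc1
F2 | step 3 | rac-anti-3-[1-(4-tert-butoxyphenyl)-1-hydroxybut-3-en-2-yl]-4-fluorobenzonitrile, (1R,2S) and (1S,2R) in equal amounts | N#Cc1ccc(F)c(c1)[C@H](C=C)[C@@H](O)c1ccc(OC(C)(C)C)cc1.N#Cc1ccc(F)c(c1)[C@@H](C=C)[C@H](O)c1ccc(OC(C)(C)C)cc1
F3 | step 5 | cis-(2R)-2-(4-tert-butoxyphenyl)-3-(1,2-dihydroxyethyl)-2,3-dihydro-1-benzofuran-5-carbonitrile, ring configuration as in 7, carbinol epimers | N#Cc1ccc2c(c1)[C@H](C(O)CO)[C@H](c1ccc(OC(C)(C)C)cc1)O2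
F4 | step 2 | (±)-1-(5-cyano-2-fluorophenyl)prop-2-en-1-yl methyl carbonate | N#Cc1ccc(F)c(c1)C(OC(=O)OC)C=C
F5 | step 10 | bis(2,5-dioxopyrrolidin-1-yl) ester of 16 | O=C1CCC(=O)N1OC(=O)/C=C/c1ccc2c(c1)[C@@H](C(=O)ON1C(=O)CCC1=O)[C@H](c1ccc(OC(C)(C)C)cc1)O2
F6 | step 10 | (2R,3R)-2-(4-tert-butoxyphenyl)-N-(4-guanidinobutyl)-5-{(1E)-3-[(4-guanidinobutyl)amino]-3-oxoprop-1-en-1-yl}-2,3-dihydro-1-benzofuran-3-carboxamide | NC(N)=NCCCCNC(=O)/C=C/c1ccc2c(c1)[C@@H](C(=O)NCCCCN=C(N)N)[C@H](c1ccc(OC(C)(C)C)cc1)O2
A1 | alternative 1 | (2R,3S)-2-(4-tert-butoxyphenyl)-3-[(tert-butyldimethylsilyloxy)methyl]-2,3-dihydro-1-benzofuran | c1ccc2c(c1)[C@@H](CO[Si](C)(C)C(C)(C)C)[C@H](c1ccc(OC(C)(C)C)cc1)O2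
A2 | alternative 1 | tert-butyl{[(2S,3R)-3-(4-tert-butoxyphenyl)-2-ethynyl-3-(ethynyloxy)propyl]oxy}dimethylsilane | C#C[C@@H](CO[Si](C)(C)C(C)(C)C)[C@H](c1ccc(OC(C)(C)C)cc1)OC#C
A3 | alternative 1 | ethyne | C#C
A4 | alternative 2 | methyl (2R,3R)-5-bromo-2-[4-(tosyloxy)phenyl]-2,3-dihydro-1-benzofuran-3-carboxylate | Brc1ccc2c(c1)[C@@H](C(=O)OC)[C@H](c1ccc(OS(=O)(=O)c3ccc(C)cc3)cc1)O2
A5 | alternative 2 | (2R)-6-bromo-2-[4-(tosyloxy)phenyl]-2,3-dihydro-4H-chromen-4-one | Brc1ccc2c(c1)C(=O)C[C@H](c1ccc(OS(=O)(=O)c3ccc(C)cc3)cc1)O2
A6 | alternative 3 | tert-butyl (2R,3R)-5-bromo-2-(4-hydroxyphenyl)-2,3-dihydro-1-benzofuran-3-carboxylate | Brc1ccc2c(c1)[C@@H](C(=O)OC(C)(C)C)[C@H](c1ccc(O)cc1)O2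
A7 | alternative 3 | tert-butyl 2-(5-bromo-2-hydroxyphenyl)-3-hydroxy-3-(4-hydroxyphenyl)propanoate, all four stereoisomers | Brc1ccc(O)c(c1)C(C(=O)OC(C)(C)C)C(O)c1ccc(O)cc1
A8 | alternative 3 | tert-butyl 2-(5-bromo-2-hydroxyphenyl)-3-(4-oxocyclohexa-2,5-dien-1-ylidene)propanoate | Brc1ccc(O)c(c1)C(C(=O)OC(C)(C)C)C=C1C=CC(=O)C=C1
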